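**Plan**
- Retrosynthetic cuts: (i) O1–C2 and C4–C4a of the 2H-pyran, back to an aryl 1,1-dimethylpropargyl ether on the oxygen para to the isobutyryl group; (ii) CH2–C8 of the methylene bridge (phenolic Mannich base plus triketone C–H); (iii) prenyl–C4 of the dienone ring (dearomative allylation); (iv) the two aryl–CO bonds.
- Forward order: both carbocycles are bought as arenes. Ring A (2-methylphloroglucinol) is acylated, blocked with Cl, dearomatised by prenylation and dechlorinated. Ring B (phloroglucinol) is acylated, O-propargylated and aminomethylated. The rings are joined through CH2 and the pyran is closed last.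
- Enabling feature: O1 is the only phenol oxygen of ring B that does not flank the acyl C=O, so the C2v-symmetric monomer can be etherified there selectively. C4a is the only unsubstituted ring carbon once C8 carries the bridge, so the Claisen / H-shift / oxa-6π cascade has one productive course.
- Stereochemistry: the single quaternary centre (R) is set by a Pd/chiral-diphosphine enantioselective dearomative prenylation at the methyl-bearing carbon; it is non-enolisable afterwards.

Key step: step 9

Assumption: all dienones are written in the enol tautomer of the target SMILES; the sense of induction of the chiral ligand in step 6 cannot be predicted with confidence, so the ligand antipode that gives the (R)-dienone 12 is to be fixed by a test run.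

**Route**

Step 1
Reactants: 1 phloroglucinol; 2 isobutyryl chloride
Product: 3 phloroisobutyrophenone
Conditions: AlCl3 (3.5 equiv), PhNO2/CH2Cl2, 0 °C → rt; aq. HCl
Reagents that add atoms: none
Why: Friedel–Crafts C-acylation of phloroglucinol should stop at the mono-ketone because the chelated acyl group deactivates the ring.

Step 2
Reactants: 3 phloroisobutyrophenone; 4 3-chloro-3-methylbut-1-yne
Product: 5 symmetric 4-O-(1,1-dimethylpropargyl) ether of 3
Conditions: K2CO3 (1.1 equiv), KI (0.2 equiv), CuI (5 mol%), acetone, 40 °C
Reagents that add atoms: none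
Why: Copper-assisted O-alkylation of a phenol with a tertiary propargylic chloride should occur at the 4-OH, the most acidic hydroxyl and the only one not hydrogen-bonded to the ketone, well below the temperature of the Claisen shift.

Step 3
Reactants: 5 propargyl ether
Product: 6 mono-Mannich base of 5
Conditions: CH2(NMe2)2 (1.0 equiv), CH2Cl2, 0 °C → rt; used crude
Reagents that add atoms: bis(dimethylamino)methane, CN(C)CN(C)C
Why: Mannich aminomethylation of an electron-rich phenol by an aminal should take place once, at one of the two equivalent free ring carbons, since the zwitterionic product is deactivated.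

Step 4
Reactants: 7 2-methylphloroglucinol; 2 isobutyryl chloride
Product: 8 3-methylphloroisobutyrophenone
Conditions: AlCl3 (3.5 equiv), PhNO2/CH2Cl2, 0 °C → rt; aq. HCl
Reagents that add atoms: none
Why: Friedel–Crafts acylation as in step 1; the two free ring positions are equivalent, so one ketone results.

Step 5
Reactants: 8 3-methylphloroisobutyrophenone
Product: 9 5-chloro derivative of 8 (fully substituted ring)
Conditions: SO2Cl2 (1.0 equiv), CH2Cl2/Et2O, 0 °C
Reagents that add atoms: sulfuryl chloride, O=S(=O)(Cl)Cl
Why: Electrophilic aromatic chlorination should take the only unsubstituted carbon; the chlorine is a temporary block that leaves the methyl-bearing carbon as the only alkyl-substituted nucleophilic site.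

Step 6
Reactants: 9 chloro ketone; 10 prenyl acetate
Product: 11 (S)-chloro dienone with the C(Me)(prenyl) quaternary centre
Conditions: Pd2(dba)3·CHCl3 (2.5 mol%), (1R,2R)-N,N'-bis[2-(diphenylphosphino)benzoyl]cyclohexane-1,2-diamine (7.5 mol%), Cs2CO3 (1.05 equiv), 1,4-dioxane, rt; 1 M HCl work-up
Reagents that add atoms: none
Why: Proposed new method: Pd(0) ionises prenyl acetate to a cationic η3-(1,1-dimethylallyl)palladium complex in the chiral pocket of the diphosphine, and the caesium phenoxide of 9 attacks its unsubstituted terminus through the methyl-bearing ring carbon, because the chlorine-bearing carbon is inductively deactivated, the acyl-bearing carbon is not nucleophilic and O-allyl ethers re-ionise under Pd(0), so the non-aromatic triketone (removed as its stabilised enolate) is the sink; the two faces of the flat nucleophile differ by having the chelated isobutyryl group or the small chlorine on the flank, which the ligand is expected to read to set the quaternary centre (descriptor S in 11 only because Cl changes the priorities; the spatial arrangement is that of the target); the closest known reaction types are the Pd/chiral-diphosphine intermolecular asymmetric allylic dearomatisation of substituted naphthols and the racemic Pd-catalysed dearomative prenylation of fully substituted acylphloroglucinols.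

Step 7
Reactants: 11 chloro dienone
Product: 12 (R)-dienone (acylfilicinic-acid-type monomer with a free ring C–H)
Conditions: Zn dust (5 equiv), AcOH/THF 1:4, 0 °C → rt
Reagents that add atoms: none
Why: Zinc reduction of a doubly activated α-chloro-β-dicarbonyl unit (zinc enolate, then protonation) should remove the blocking chlorine without touching the prenyl alkene or the non-enolisable stereocentre.

Step 8
Reactants: 12 (R)-dienone; 6 Mannich base
Product: 14 methylene-bridged propargyl ether, via o-quinone methide 13 (not isolated)
Conditions: 1,4-dioxane, 55 °C, slow addition of 6 (1.2 equiv) to 12; dilute citric acid work-up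
Reagents that add atoms: none
Why: The acidic triketone protonates the Mannich base, which loses dimethylamine to the o-quinone methide 13, and the only C–H carbon of 12 adds to it in a Michael reaction with rearomatisation of ring B (o-quinone methide alkylation of a 1,3-dicarbonyl compound), without touching the stereocentre.

Step 9
Reactants: 14 methylene-bridged propargyl ether
Product: 18 target chromene, via allenyl dienone 15 (not isolated), via o-allenylphenol 16 (not isolated), via vinyl o-quinone methide 17 (not isolated)
Conditions: degassed toluene (0.02 M), 110 °C, sealed tube, Ar, dark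
Reagents that add atoms: none
Why: On heating, the aryl 1,1-dimethylpropargyl ether undergoes an aromatic propargyl Claisen [3,3] shift that delivers the alkyne terminus to C5' of ring B to give allenyl dienone 15, which enolises to o-allenylphenol 16; a 1,5-hydrogen shift from the freed phenol O–H to the central allene carbon then gives the (Z)-vinyl o-quinone methide 17, which closes to the 2H-pyran. The closest known reaction type is the thermal rearrangement of aryl 1,1-dimethylpropargyl ethers to 2,2-dimethyl-2H-chromenes, which tolerates free acylphloroglucinol-type phenols. The pyran closes by thermal disrotatory oxa-6π electrocyclisation of the 1-oxatriene O=C6'–C5'=CH–CH=CMe2, which forms O1–C2 after the [3,3] step has formed C4–C4a. No stereocentre is created (the sp3 carbon of 15 is lost on enolisation), and the quaternary (R) centre of ring A is non-enolisable and a spectator. The step needs ortho-regioselectivity and closure through the former ether oxygen: the other ortho carbon carries the CH2 bridge, so a shift there gives only a non-enolisable dienone that reverts, and the ether oxygen is the one that becomes the dienone carbonyl and then the free phenol next to the allene, while the C4'–OH is held in the hydrogen bond to the isobutyryl C=O. Neutral, non-polar, dilute conditions are chosen so that the methylene bridge and the prenyl group are not disturbed.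

**Compound list**
1 | phloroglucinol (benzene-1,3,5-triol) | Oc1cc(O)cc(O)c1 | starting material
2 | isobutyryl chloride (2-methylpropanoyl chloride) | CC(C)C(=O)Cl | starting material
3 | 2-methyl-1-(2,4,6-trihydroxyphenyl)propan-1-one | CC(C)C(=O)c1c(O)cc(O)cc1O | intermediate
4 | 3-chloro-3-methylbut-1-yne | CC(C)(Cl)C#C | starting material
5 | 1-{2,6-dihydroxy-4-[(2-methylbut-3-yn-2-yl)oxy]phenyl}-2-methylpropan-1-one | CC(C)C(=O)c1c(O)cc(OC(C)(C)C#C)cc1O | intermediate
6 | 1-{3-[(dimethylamino)methyl]-2,6-dihydroxy-4-[(2-methylbut-3-yn-2-yl)oxy]phenyl}-2-methylpropan-1-one | CC(C)C(=O)c1c(O)cc(OC(C)(C)C#C)c(CN(C)C)c1O | intermediate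
7 | 2-methylbenzene-1,3,5-triol (2-methylphloroglucinol) | Cc1c(O)cc(O)cc1O | starting material
8 | 2-methyl-1-(2,4,6-trihydroxy-3-methylphenyl)propan-1-one | CC(C)C(=O)c1c(O)cc(O)c(C)c1O | intermediate
9 | 1-(3-chloro-2,4,6-trihydroxy-5-methylphenyl)-2-methylpropan-1-one | CC(C)C(=O)c1c(O)c(Cl)c(O)c(C)c1O | intermediate
10 | 3-methylbut-2-en-1-yl acetate (prenyl acetate) | CC(C)=CCOC(C)=O | starting material
11 | (4S)-2-chloro-3,5-dihydroxy-4-methyl-4-(3-methylbut-2-en-1-yl)-6-(2-methylpropanoyl)cyclohexa-2,5-dien-1-one | CC(C)=CC[C@]1(C)C(O)=C(Cl)C(=O)C(C(=O)C(C)C)=C1O | intermediate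
12 | (4R)-3,5-dihydroxy-4-methyl-4-(3-methylbut-2-en-1-yl)-2-(2-methylpropanoyl)cyclohexa-2,5-dien-1-one | CC(C)=CC[C@]1(C)C(O)=CC(=O)C(C(=O)C(C)C)=C1O | intermediate
13 | 3-hydroxy-6-methylidene-5-[(2-methylbut-3-yn-2-yl)oxy]-2-(2-methylpropanoyl)cyclohexa-2,4-dien-1-one (o-quinone methide from 6) | CC(C)C(=O)C1=C(O)C=C(OC(C)(C)C#C)C(=C)C1=O | intermediate
14 | (4R)-6-({2,4-dihydroxy-6-[(2-methylbut-3-yn-2-yl)oxy]-3-(2-methylpropanoyl)phenyl}methyl)-3,5-dihydroxy-4-methyl-4-(3-methylbut-2-en-1-yl)-2-(2-methylpropanoyl)cyclohexa-2,5-dien-1-one | CC(C)=CC[C@]1(C)C(O)=C(Cc2c(O)c(C(=O)C(C)C)c(O)cc2OC(C)(C)C#C)C(=O)C(C(=O)C(C)C)=C1O | intermediate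
15 | allenyl dienone: 14 with ring B as the 3,5-dihydroxy-6-(3-methylbuta-1,2-dien-1-yl)-4-(2-methylpropanoyl)-6H-cyclohexa-2,4-dien-1-one attached through its C2 to the bridge (new sp3 carbon, either configuration; ring A centre R) | CC(C)=CC[C@]1(C)C(O)=C(CC2=C(O)C(C(=O)C(C)C)=C(O)C(C=C=C(C)C)C2=O)C(=O)C(C(=O)C(C)C)=C1O | intermediate
16 | o-allenylphenol: (4R)-dienone carrying a [2,4,6-trihydroxy-5-(3-methylbuta-1,2-dien-1-yl)-3-(2-methylpropanoyl)phenyl]methyl group at C6 | CC(C)=CC[C@]1(C)C(O)=C(Cc2c(O)c(C(=O)C(C)C)c(O)c(C=C=C(C)C)c2O)C(=O)C(C(=O)C(C)C)=C1O | intermediate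
17 | vinyl o-quinone methide: ring B as the 3,5-dihydroxy-6-[(Z)-3-methylbut-2-en-1-ylidene]-4-(2-methylpropanoyl)cyclohexa-2,4-dien-1-one (ring A centre R) | CC(C)=CC[C@]1(C)C(O)=C(CC2=C(O)C(C(=O)C(C)C)=C(O)/C(=C/C=C(C)C)C2=O)C(=O)C(C(=O)C(C)C)=C1O | intermediate
18 | (4R)-6-{[5,7-dihydroxy-2,2-dimethyl-6-(2-methylpropanoyl)-2H-chromen-8-yl]methyl}-3,5-dihydroxy-4-methyl-4-(3-methylbut-2-en-1-yl)-2-(2-methylpropanoyl)cyclohexa-2,5-dien-1-one | CC(C)=CC[C@]1(C)C(O)=C(Cc2c(O)c(C(=O)C(C)C)c(O)c3c2OC(C)(C)C=C3)C(=O)C(C(=O)C(C)C)=C1O | target

**Count**
Total steps: 9. Longest linear sequence: 6 (steps 4, 5, 6, 7, 8, 9).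

**Steps most likely to fail**

1. Step 6 (Proposed new method). What may go wrong: poor facial discrimination of the flat phenoxide by the chiral pocket, competing C-allylation at the chlorine-bearing carbon, or attack at the substituted allyl terminus. Fallback by known chemistry, setting out from 9: dearomative C-prenylation with prenyl bromide and NaOMe in MeOH at 0 °C (the classical alkylation of fully substituted acylphloroglucinols) should give the racemic chloro dienone F1. Zn/AcOH then gives the racemic dienone F2. F2 is resolved by fractional crystallisation of its salt with a single enantiomer of N,N-dimethyl-1-phenylethylamine from EtOAc/heptane, the salt of the R acid F3 being collected while the salt of the S acid F4 stays in the mother liquor (the amine enantiomer that makes F3 the less soluble salt is the one used). Partition of F3 between dilute HCl and EtOAc comes back to the route at 12.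

2. Step 9 (key step). What may go wrong: thermal retro-Michael opening of the methylene bridge with recombination to symmetrical dimers, acid-induced loss of the tertiary propargyl group by the triketone, closure through the acyl-flanked oxygen, or sigmatropic wandering of the prenyl group that erodes the enantiomeric purity. Fallback, setting out from 3 and 12: aminomethylation of 3 with bis(dimethylamino)methane should give the Mannich base F5. Heating F5 with 12 in dioxane at 55 °C gives the bridged trihydroxy compound F6. F6 with 3-methylbut-2-enal and catalytic ethylenediammonium diacetate in MeOH at rt should close the pyran by Knoevenagel condensation and oxa-6π electrocyclisation through the non-chelated oxygen, which comes back to the route at 18.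

3. Step 8. What may go wrong: oligomerisation of the o-quinone methide through the free ring carbon of 6 or 14, exchange of the bridge to symmetrical dimers, or premature rearrangement of the propargyl ether. Fallback, setting out from 5 and 12: Vilsmeier–Haack formylation of 5 (POCl3, DMF, MeCN, 0 °C; aq. NaOAc) should give the aldehyde F7. F7, 12, Hantzsch ester and catalytic L-proline in CH2Cl2 at rt then undergo three-component reductive alkylation: Knoevenagel condensation to the arylmethylidene trione F8 (not isolated, E/Z mixture) and conjugate hydride transfer, which comes back to the route at 14.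

**Further compounds**
F1 | step 6 | rac-2-chloro-3,5-dihydroxy-4-methyl-4-(3-methylbut-2-en-1-yl)-6-(2-methylpropanoyl)cyclohexa-2,5-dien-1-one | CC(C)=CCC1(C)C(O)=C(Cl)C(=O)C(C(=O)C(C)C)=C1O
F2 | step 6 | rac-3,5-dihydroxy-4-methyl-4-(3-methylbut-2-en-1-yl)-2-(2-methylpropanoyl)cyclohexa-2,5-dien-1-one | CC(C)=CCC1(C)C(O)=CC(=O)C(C(=O)C(C)C)=C1O
F3 | step 6 | N,N-dimethyl-1-phenylethylammonium salt of (R)-12 (configuration of the amine not encoded in the SMILES of F3 and F4) | CC(C)=CC[C@]1(C)C(O)=CC(=O)C(C(=O)C(C)C)=C1[O-].CC([NH+](C)C)c1ccccc1
F4 | step 6 | N,N-dimethyl-1-phenylethylammonium salt of the (S)-enantiomer of 12 | CC(C)=CC[C@@]1(C)C(O)=CC(=O)C(C(=O)C(C)C)=C1[O-].CC([NH+](C)C)c1ccccc1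
F5 | step 9 | 1-{3-[(dimethylamino)methyl]-2,4,6-trihydroxyphenyl}-2-methylpropan-1-one | CC(C)C(=O)c1c(O)cc(O)c(CN(C)C)c1O
F6 | step 9 | (4R)-3,5-dihydroxy-4-methyl-4-(3-methylbut-2-en-1-yl)-2-(2-methylpropanoyl)-6-{[2,4,6-trihydroxy-3-(2-methylpropanoyl)phenyl]methyl}cyclohexa-2,5-dien-1-one | CC(C)=CC[C@]1(C)C(O)=C(Cc2c(O)c(C(=O)C(C)C)c(O)cc2O)C(=O)C(C(=O)C(C)C)=C1O
F7 | step 8 | 2,4-dihydroxy-6-[(2-methylbut-3-yn-2-yl)oxy]-3-(2-methylpropanoyl)benzaldehyde | CC(C)C(=O)c1c(O)cc(OC(C)(C)C#C)c(C=O)c1O
F8 | step 8 | arylmethylidene trione from F7 and 12 (exocyclic C=C, E/Z mixture, ring A centre S) | CC(C)=CC[C@]1(C)C(=O)C(=Cc2c(O)c(C(=O)C(C)C)c(O)cc2OC(C)(C)C#C)C(=O)C(C(=O)C(C)C)=C1O
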